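Ring A is cut at C1–C6 and C1–C2, which unfolds it into a linear 1-aryl-1,3,5-triketone and dimethyl oxalate. The key step exploits the pattern of ring A, in which C1 carries the ester carbon, C2 the aroyl group and C3 and C5 oxygen: this is the imprint of a poly-β-carbonyl chain extended at its methyl end by an oxalyl unit and closed by aldol condensation. One operation thus forges both bonds, aromatises ring A and delivers the methyl ester. The precursor is the triketone carrying the chlorinated, MOM-protected orcinol ring B; the two new phenols are afterwards told apart by the hydrogen bond of the C3 hydroxyl.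

Key step: step 5

Remark: the poly-β-carbonyl compounds 8, 11 and 12 are drawn as keto tautomers although they should exist largely as enols. The two stereocentres of the transient aldol 12 form without control and vanish on aromatisation. Anhydrous orcinol is assumed.

Step 1
Reactants: 1 orcinol (5-methylbenzene-1,3-diol)
Product: 2 4-chloro-5-methylbenzene-1,3-diol (4-chloroorcinol)
Conditions: SO2Cl2 (1.0 equiv), Et2O, 0 °C to rt
Reagents that add atoms: sulfuryl chloride, O=S(=O)(Cl)Cl
Why: Electrophilic aromatic chlorination: resorcinols react fastest at C4, which is para to one hydroxyl and ortho to the other, rather than at C2 between the two hydroxyls, and one equivalent of sulfuryl chloride at low temperature limits a second chlorination.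

Step 2
Reactants: 2 4-chloro-5-methylbenzene-1,3-diol
Product: 3 2-chloro-1,5-bis(methoxymethoxy)-3-methylbenzene
Conditions: MOMCl (2.5 equiv), iPr2NEt (3 equiv), CH2Cl2, 0 °C to rt
Reagents that add atoms: chloromethyl methyl ether, COCCl
Why: Williamson-type O-alkylation of both phenols by the reactive α-chloro ether gives acetal ethers that are stable to the organolithium and amide bases ahead and direct the metalation of the next step.

Step 3
Reactants: 3 2-chloro-1,5-bis(methoxymethoxy)-3-methylbenzene
Product: 5 methyl 3-chloro-2,6-bis(methoxymethoxy)-4-methylbenzoate, via aryllithium 4 (not isolated)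
Conditions: n-BuLi (1.1 equiv), TMEDA, THF, 0 °C; then transferred into ClCO2Me (3 equiv), THF, −78 °C
Reagents that add atoms: methyl chloroformate, COC(=O)Cl
Why: Directed ortho-metalation followed by acylation: the hydrogen flanked by both MOM ethers is removed selectively through double coordination of lithium, the aryl chloride exchanges too slowly to interfere and lies meta to the lithium so that no aryne can form, and inverse addition to excess chloroformate stops the reaction at the hindered ester.

Step 4
Reactants: 5 methyl 3-chloro-2,6-bis(methoxymethoxy)-4-methylbenzoate; 6 acetylacetone (pentane-2,4-dione)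
Product: 8 1-[3-chloro-2,6-bis(methoxymethoxy)-4-methylphenyl]hexane-1,3,5-trione, via dilithio-acetylacetone 7 (not isolated)
Conditions: 6 (3 equiv), LiN(iPr)2 (6 equiv), THF, 0 °C; then 5, 0 °C to rt; AcOH quench
Reagents that add atoms: none
Why: Claisen acylation of a 1,3-diketone dianion at its terminal carbon, the most nucleophilic site; the ester cannot enolise, its two ortho alkoxy groups slow but should not block addition, and excess dianion compensates for the proton that the more acidic triketone product removes.

Step 5
Reactants: 8 1-[3-chloro-2,6-bis(methoxymethoxy)-4-methylphenyl]hexane-1,3,5-trione; 9 dimethyl oxalate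
Product: 13 methyl 2-[3-chloro-2,6-bis(methoxymethoxy)-4-methylbenzoyl]-3,5-dihydroxybenzoate, via triketone trianion 10 (not isolated), via tetraketo ester 11 (not isolated), via cyclic aldol 12 (not isolated)
Conditions: LiN(iPr)2 (4.2 equiv), THF, −78 to 0 °C; (CO2Me)2 (1.2 equiv), −78 to 0 °C; AcOH, then CH3CO2Na, MeOH, rt
Reagents that add atoms: none
Why: Four equivalents of LiN(iPr)2 strip both internal methylenes and the terminal methyl of 8, and the terminal carbanion of trianion 10, the last formed and least delocalised, attacks dimethyl oxalate in a Claisen acylation that expels methoxide and forms C6–C1 of ring A, the fourth equivalent of base taking up the newly acidified proton of 11. After buffering with acetic acid and sodium acetate, the C2 methylene of 11, flanked by the aryl ketone and the C3 carbonyl and hence the most acidic, adds to the ketone carbonyl next to the ester in an intramolecular aldol reaction that forms C1–C2; the six-membered ring closes in the 6-exo-trig mode, and loss of water from 12 followed by enolisation of the C3 and C5 ketones aromatises it to the resorcinol. The closest known reaction type is the ester acylation of β-polyketone polyanions and the biomimetic aldol cyclisation of the resulting polyketo esters to resorcinols. No stereocentre remains, since the two created in 12 are destroyed on aromatisation. The step needs terminal rather than internal C-acylation, secured by the reactivity order of the carbanion sites in the trianion, and it needs the C2-to-C1 folding rather than attack of C6 on the aryl ketone, O-cyclisation to a pyranone or Claisen closure onto the ester carbon, secured by the high electrophilicity of the ketone adjacent to the ester, by the shielding of the aryl ketone by its two ortho MOM ethers and by a near-neutral medium. The aryl chloride has substituents in both ortho positions, so the amide base cannot generate an aryne.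

Step 6
Reactants: 13 methyl 2-[3-chloro-2,6-bis(methoxymethoxy)-4-methylbenzoyl]-3,5-dihydroxybenzoate
Product: 14 methyl 2-[3-chloro-2,6-bis(methoxymethoxy)-4-methylbenzoyl]-3-hydroxy-5-(methoxymethoxy)benzoate
Conditions: MOMCl (1.1 equiv), iPr2NEt (1.5 equiv), CH2Cl2, 0 °C
Reagents that add atoms: chloromethyl methyl ether, COCCl
Why: Chemoselective O-alkylation: the C5 hydroxyl, para to the ketone and free of hydrogen bonding, is the more acidic and accessible phenol, whereas the C3 hydroxyl is held in a six-membered hydrogen bond to the benzophenone carbonyl; an acetal is chosen because it neither migrates nor cleaves under the carbonate base of the next step and leaves together with the other two at the end.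

Step 7
Reactants: 14 methyl 2-[3-chloro-2,6-bis(methoxymethoxy)-4-methylbenzoyl]-3-hydroxy-5-(methoxymethoxy)benzoate
Product: 15 methyl 2-[3-chloro-2,6-bis(methoxymethoxy)-4-methylbenzoyl]-3-methoxy-5-(methoxymethoxy)benzoate
Conditions: MeI (3 equiv), K2CO3, DMF, 40 °C
Reagents that add atoms: iodomethane, CI
Why: Williamson methylation of the remaining, chelated phenol, whose hydrogen bond is broken by carbonate in a dipolar aprotic solvent; the MOM ethers, the methyl ester and the aryl chloride are inert to these conditions.

Step 8
Reactants: 15 methyl 2-[3-chloro-2,6-bis(methoxymethoxy)-4-methylbenzoyl]-3-methoxy-5-(methoxymethoxy)benzoate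
Product: 16 monochlorosulochrin, methyl 2-(3-chloro-2,6-dihydroxy-4-methylbenzoyl)-5-hydroxy-3-methoxybenzoate
Conditions: HCl (cat.), MeOH, 40 °C
Reagents that add atoms: none
Why: Acid-catalysed acetal exchange (transacetalisation to dimethoxymethane) frees the three phenols, methanol as solvent makes any ester exchange degenerate, and the aryl methyl ether, the ketone and the chloride are stable to dilute acid.

Compound list
1 | orcinol (5-methylbenzene-1,3-diol) | Cc1cc(O)cc(O)c1 | starting material
2 | 4-chloro-5-methylbenzene-1,3-diol | Cc1cc(O)cc(O)c1Cl | intermediate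
3 | 2-chloro-1,5-bis(methoxymethoxy)-3-methylbenzene | Cc1cc(OCOC)cc(OCOC)c1Cl | intermediate
4 | [3-chloro-2,6-bis(methoxymethoxy)-4-methylphenyl]lithium | Cc1cc(OCOC)c([Li])c(OCOC)c1Cl | intermediate (not isolated)
5 | methyl 3-chloro-2,6-bis(methoxymethoxy)-4-methylbenzoate | COC(=O)c1c(OCOC)cc(C)c(Cl)c1OCOC | intermediate
6 | acetylacetone (pentane-2,4-dione) | CC(=O)CC(C)=O | starting material
7 | dilithio-acetylacetone (dilithium dianion of pentane-2,4-dione, drawn as the dienediolate) | [Li+].[Li+].C=C([O-])C=C(C)[O-] | intermediate (not isolated)
8 | 1-[3-chloro-2,6-bis(methoxymethoxy)-4-methylphenyl]hexane-1,3,5-trione | CC(=O)CC(=O)CC(=O)c1c(OCOC)cc(C)c(Cl)c1OCOC | intermediate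
9 | dimethyl oxalate | COC(=O)C(=O)OC | starting material
10 | trilithium trianion of 8 (drawn as the trienetriolate, enolate geometry undefined) | [Li+].[Li+].[Li+].C=C([O-])C=C([O-])C=C([O-])c1c(OCOC)cc(C)c(Cl)c1OCOC | intermediate (not isolated)
11 | methyl 8-[3-chloro-2,6-bis(methoxymethoxy)-4-methylphenyl]-2,4,6,8-tetraoxooctanoate | COC(=O)C(=O)CC(=O)CC(=O)CC(=O)c1c(OCOC)cc(C)c(Cl)c1OCOC | intermediate (not isolated)
12 | methyl 2-[3-chloro-2,6-bis(methoxymethoxy)-4-methylbenzoyl]-1-hydroxy-3,5-dioxocyclohexane-1-carboxylate (mixture of stereoisomers) | COC(=O)C1(O)CC(=O)CC(=O)C1C(=O)c1c(OCOC)cc(C)c(Cl)c1OCOC | intermediate (not isolated)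
13 | methyl 2-[3-chloro-2,6-bis(methoxymethoxy)-4-methylbenzoyl]-3,5-dihydroxybenzoate | COC(=O)c1cc(O)cc(O)c1C(=O)c1c(OCOC)cc(C)c(Cl)c1OCOC | intermediate
14 | methyl 2-[3-chloro-2,6-bis(methoxymethoxy)-4-methylbenzoyl]-3-hydroxy-5-(methoxymethoxy)benzoate | COC(=O)c1cc(OCOC)cc(O)c1C(=O)c1c(OCOC)cc(C)c(Cl)c1OCOC | intermediate
15 | methyl 2-[3-chloro-2,6-bis(methoxymethoxy)-4-methylbenzoyl]-3-methoxy-5-(methoxymethoxy)benzoate | COC(=O)c1cc(OCOC)cc(OC)c1C(=O)c1c(OCOC)cc(C)c(Cl)c1OCOC | intermediate
16 | monochlorosulochrin, methyl 2-(3-chloro-2,6-dihydroxy-4-methylbenzoyl)-5-hydroxy-3-methoxybenzoate | COC(=O)c1cc(O)cc(OC)c1C(=O)c1c(O)cc(C)c(Cl)c1O | target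

Total step count: 8. Longest linear sequence: 8 steps, from orcinol 1 to 16.

Steps most likely to fail

Step 5. The acylation may be misdirected (attack through an internal carbon or through oxygen, or twofold attack on the oxalate). The tetraketo ester may also fold wrongly: O-cyclisation to a pyranone, Claisen closure onto the ester carbon, or aldol addition to the aryl ketone. Hydrolysis of the activated ester is a further risk. The fallback builds ring A by cycloaddition instead of by folding; it sets out from 3 and comes back at 13. Lithiation of 3 as in step 3 gives aryllithium 4, and a DMF quench should give 3-chloro-2,6-bis(methoxymethoxy)-4-methylbenzaldehyde F1. Addition of lithium methyl propiolate (methyl propiolate, LiN(iPr)2, THF, −78 °C) should give racemic methyl 4-[3-chloro-2,6-bis(methoxymethoxy)-4-methylphenyl]-4-hydroxybut-2-ynoate F2. Oxidation with MnO2 in CH2Cl2 should give methyl 4-[3-chloro-2,6-bis(methoxymethoxy)-4-methylphenyl]-4-oxobut-2-ynoate F3. Diels–Alder reaction of F3 with 1-methoxy-1,3-bis(trimethylsilyloxy)buta-1,3-diene (toluene, rt to 60 °C) should give methyl 2-[3-chloro-2,6-bis(methoxymethoxy)-4-methylbenzoyl]-3-methoxy-3,5-bis(trimethylsilyloxy)cyclohexa-1,4-diene-1-carboxylate F4, which is not isolated. The nucleophilic CH2 terminus of the diene is expected to bond to the alkyne carbon β to the ketone. On work-up with dilute citric acid F4 should lose methanol and both silyl groups and aromatise to 13.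

Step 4. Addition to the doubly ortho-substituted ester may be so slow that proton transfer and self-condensation of the dianion take over. The fallback replaces attack on a shielded ester by attack on an aldehyde; it sets out from 3 and comes back at 8. The aldehyde F1, made from 3 through 4 as described for step 5, is treated with dilithio-acetylacetone 7 (THF, −78 °C). Terminal aldol addition should give racemic 6-[3-chloro-2,6-bis(methoxymethoxy)-4-methylphenyl]-6-hydroxyhexane-2,4-dione F5. Oxidation of the benzylic carbinol with Dess–Martin periodinane (NaHCO3, CH2Cl2) should give 8.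

Step 1. Site selectivity may be poor and chlorination may run on to the dichloride. The fallback postpones the halogenation until symmetry fixes its position; it sets out from 1 and comes back at 5. Orcinol 1 is protected (MOMCl, iPr2NEt, CH2Cl2) to 1,3-bis(methoxymethoxy)-5-methylbenzene F6. Metalation between the ethers (n-BuLi, TMEDA, THF, 0 °C) gives [2,6-bis(methoxymethoxy)-4-methylphenyl]lithium F7, which is quenched with methyl chloroformate to methyl 2,6-bis(methoxymethoxy)-4-methylbenzoate F8. The two open ring positions of F8 are equivalent, each ortho to one ether and para to the other, so monochlorination with N-chlorosuccinimide (1.0 equiv, DMF, rt to 40 °C) can give only 5.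

Further compounds
F1 | step 5 | 3-chloro-2,6-bis(methoxymethoxy)-4-methylbenzaldehyde | O=Cc1c(OCOC)cc(C)c(Cl)c1OCOC
F2 | step 5 | methyl 4-[3-chloro-2,6-bis(methoxymethoxy)-4-methylphenyl]-4-hydroxybut-2-ynoate (racemic) | COC(=O)C#CC(O)c1c(OCOC)cc(C)c(Cl)c1OCOC
F3 | step 5 | methyl 4-[3-chloro-2,6-bis(methoxymethoxy)-4-methylphenyl]-4-oxobut-2-ynoate | COC(=O)C#CC(=O)c1c(OCOC)cc(C)c(Cl)c1OCOC
F4 | step 5 | methyl 2-[3-chloro-2,6-bis(methoxymethoxy)-4-methylbenzoyl]-3-methoxy-3,5-bis(trimethylsilyloxy)cyclohexa-1,4-diene-1-carboxylate (racemic, not isolated) | COC(=O)C1=C(C(=O)c2c(OCOC)cc(C)c(Cl)c2OCOC)C(OC)(O[Si](C)(C)C)C=C(O[Si](C)(C)C)C1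
F5 | step 4 | 6-[3-chloro-2,6-bis(methoxymethoxy)-4-methylphenyl]-6-hydroxyhexane-2,4-dione (racemic) | CC(=O)CC(=O)CC(O)c1c(OCOC)cc(C)c(Cl)c1OCOC
F6 | step 1 | 1,3-bis(methoxymethoxy)-5-methylbenzene | COCOc1cc(C)cc(OCOC)c1
F7 | step 1 | [2,6-bis(methoxymethoxy)-4-methylphenyl]lithium (not isolated) | [Li]c1c(OCOC)cc(C)cc1OCOC
F8 | step 1 | methyl 2,6-bis(methoxymethoxy)-4-methylbenzoate | COC(=O)c1c(OCOC)cc(C)cc1OCOC
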